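Assumption: the target has no stereocenter and no stereogenic double bond, so no stereocontrol is needed; 7 and the transient intermediates 9, 11 and 13 are racemic, and their stereocenters disappear in step 5.

## Structural features

- The target is a flavone. Benzo ring A (C4a, C5, C6, C7, C8, C8a) is fused through the C4a–C8a bond to pyranone ring C (O1, C2, C3, C4). C2 carries a 4-hydroxyphenyl ring B and C8 carries a 4-hydroxybenzyl group.
- Ring A is a phloroglucinol nucleus with oxygen on C5 (OH, hydrogen-bonded to the C4 carbonyl), on C7 (OH) and on C8a (ring oxygen O1). C4a bears the acyl carbon C4, C8 the benzyl carbon, and only C6 bears hydrogen.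
- There are no stereocenters, so none stand next to each other.
- The fragile groups are the four phenols and the electron-rich diarylmethane, which strong acid can cleave by ipso-protonation of ring A at C8.
- The 5,7-dihydroxyflavone core is also fragile: ring C can open and reclose through the other ortho oxygen (Wessely–Moser rearrangement), which would move the benzyl group from C8 to C6.
- The real difficulty is to place the benzyl group on C8 and not on C6. Both carbons lie between two oxygens and are electronically almost alike. In any open-chain acylphloroglucinol precursor they differ only in which ortho oxygen becomes O1.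
- The key step exploits two facts: C8 is the only ring A carbon bonded to C8a, the carbon that carries O1, and the C4a–C8a bond is also a C=C bond of the pyranone. Ring A is therefore built onto a finished pyranone, from a side-chain carbon on the O1-bearing pyranone carbon (future C8) to the only ring carbon next to it (future C4a). C8 versus C6 is then decided by connectivity.

## Logic of the disconnections

**15 from 14.** The bonds cut are the two O–CH3 bonds of the aryl methyl ethers and the O–CH2CH3 bond at C7. The ethyl group arrives with the alkyne of the key step and the methyl groups with the two aryl building blocks, and all three leave in one operation. The gain is that no free phenol has to pass through carbanion, acid chloride and ketene chemistry. The forward step must cleave three ethers without ipso-protonation of ring A at C8 and without opening ring C.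

**14 from 7 and 8 (key disconnection).** In one sentence: ring A of the flavone is made by benzannulation of a pyranonyl(benzyl)ketene, derived from 7, with ynol ether 8.
- Bonds cut: C4a–C5, C5–C6 and C7–C8 of ring A. Going backwards, the bond between C5 and C8 is restored as the carboxyl-to-α-carbon bond of 7.
- Atom origin: C5 and its oxygen come from the carboxyl group of 7, C6 and C7 with the C7 oxygen from the two carbons of 8, C8 from the α-carbon of 7, and C4a and C8a from a C=C bond of the pyranone of 7.
- Reason: the α-carbon of 7 already carries the benzyl group and sits on the O1-bearing pyranone carbon, whose only other ring neighbour is the future C4a. No C6/C8 choice is left.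
- Gain: a bicyclic, fully differentiated ring A is reduced to a monocyclic pyranone with a three-carbon side chain and a two-carbon alkyne.
- Demand: the ketene must form from 7 under conditions the pyranone tolerates, the [2+2] addition of 8 must be regioselective, and the resulting cyclobutenone must open and close onto pyranone C3.

**7 from 6.** The bond cut is the one between the α-carbon and the carboxyl carbon. The CH2 group next to the pyranone in 6 is a vinylogous α-position, so its carbanion can take up a one-carbon electrophile. The gain is a one-step preparation of the ketene precursor. The forward step needs selective deprotonation at this CH2 and an acid that survives isolation without losing CO2.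

**6 from 4 and 5.** The bond cut is the CH2–CH2 bond between the lateral carbon of the pyranone and the benzylic carbon. The 6-methyl group of 4 is the acidic lateral position and 5 is a reactive benzylic electrophile. The gain is that the benzyl arene is attached to the future C8 before ring A exists. The forward step needs mono-alkylation at the exocyclic carbon.

**4 from 3.** The bond cut is the ring C–O bond of the pyranone, made in the forward direction with loss of water. A 1,3,5-triketone can close to only one 4-pyranone. The gain is an open-chain precursor. The forward step needs acid strong enough for cyclodehydration but harmless to the anisyl ring.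

**3 from 1 and 2.** The bond cut is the one between the aroyl carbon and the adjacent CH2. The terminal carbon of a 1,3-diketone dianion is acylated by an aryl ester. The gain is two commercial materials. The forward step needs acylation at the terminal methyl and not at the central CH2.

## Other disconnections considered

**Alternative 1:** the first plan that comes to mind cuts O1–C2 and C2–C3 of ring C.
- Forward: the C-benzylated phloroacetophenone A1 is protected and condensed with an aryl aldehyde to the 2'-hydroxychalcone A2. Oxidative cyclization (oxa-Michael addition, then dehydrogenation with I2 in DMSO) closes ring C.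
- Ground for preferring the chosen plan: A1 has two ortho hydroxyls flanking the acyl group, one next to the benzyl group and one next to hydrogen. Which one closes decides C8 against C6. Control would rest on a selective protection that tells apart two chelated hydroxyls of nearly equal acidity.
- The step count is similar, so the ground is regiochemical certainty and not step economy. The chosen plan fixes the position by connectivity.

**Alternative 2:** cut the C8–CH2 bond on the complete flavone.
- Forward: acid-promoted Friedel–Crafts benzylation of the parent 5,7,4'-trihydroxyflavone A3 by the p-quinone methide A4 generated in situ.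
- Ground for preferring the chosen plan: this is the shortest plan on paper, but C6 and C8 of A3 are both activated by two oxygens and nothing in A3 distinguishes them decisively. The 6-benzyl isomer A5 and double benzylation are expected to compete. The acid needed is also the condition under which a benzyl group on ring A can migrate.

**Alternative 3:** keep ring A for last but close it by an ionic step, cutting only C4a–C5.
- Forward: 7 would be homologated by two carbons to the β-keto ester A6. Intramolecular acylation of pyranone C3 by the ester carbonyl (a polyketide-like Claisen or Friedel–Crafts closure) would give the 5,7-dihydroxyflavone A7.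
- Ground for preferring the chosen plan: pyranone C3 is only a weak nucleophile. Under base A6 becomes an enolate and its ester loses electrophilicity. Under strong acid the pyranone is O-protonated and C3 is deactivated, while the β-keto ester is prone to lose its ester carbon.
- The ketene of the chosen plan is a far stronger electrophile for the same C4a–C5 bond, brings C6 and C7 in the same operation, and saves a step.

Key step: step 5

## Route

Step 1
Reactants: 1 pentane-2,4-dione; 2 methyl 4-methoxybenzoate
Product: 3 1-(4-methoxyphenyl)hexane-1,3,5-trione
Conditions: NaH (excess), DME, reflux; then aq. HCl, 0 °C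
Reagents that add atoms: none
Why: Claisen-type γ-aroylation of a 1,3-diketone: under excess NaH the diketone reacts through its dianion at the terminal methyl carbon, and the trione is kept from further reaction as its polyanion until the acidic quench.

Step 2
Reactants: 3 1-(4-methoxyphenyl)hexane-1,3,5-trione
Product: 4 2-(4-methoxyphenyl)-6-methyl-4H-pyran-4-one
Conditions: conc. H2SO4, 0 °C; then ice-water
Reagents that add atoms: none
Why: Acid-mediated cyclodehydration of a 1,3,5-triketone to a 4-pyranone: the enol oxygen of one terminal carbonyl adds to the other and water is lost, and only one pyranone can form; the anisyl ring is deactivated towards sulfonation by the protonated carbonyl system at 0 °C.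

Step 3
Reactants: 4 2-(4-methoxyphenyl)-6-methyl-4H-pyran-4-one; 5 1-(chloromethyl)-4-methoxybenzene (4-methoxybenzyl chloride)
Product: 6 2-(4-methoxyphenyl)-6-[2-(4-methoxyphenyl)ethyl]-4H-pyran-4-one
Conditions: LiN(SiMe3)2, THF, −78 °C; then 5, DMPU, −78 to 0 °C
Reagents that add atoms: none
Why: Lateral (vinylogous) deprotonation of the 6-methyl group gives a dienolate that is alkylated at the exocyclic carbon, because attack through ring carbon C5 would give up the cyclic conjugation of the pyranone.

Step 4
Reactants: 6 2-(4-methoxyphenyl)-6-[2-(4-methoxyphenyl)ethyl]-4H-pyran-4-one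
Product: 7 3-(4-methoxyphenyl)-2-[6-(4-methoxyphenyl)-4-oxo-4H-pyran-2-yl]propanoic acid (racemic)
Conditions: LiN(i-Pr)2, THF, −78 °C; CO2 (g), −78 °C; then cold 1 M HCl to pH 3
Reagents that add atoms: carbon dioxide, O=C=O
Why: Second lateral deprotonation at the CH2 next to the pyranone (C2 and C6 of the ring are substituted, so no ring position competes) and carboxylation of the carbanion; the new stereocenter forms racemic and is erased in step 5.

Step 5
Reactants: 7 3-(4-methoxyphenyl)-2-[6-(4-methoxyphenyl)-4-oxo-4H-pyran-2-yl]propanoic acid; 8 ethoxyethyne (ethoxyacetylene)
Product: 14 7-ethoxy-5-hydroxy-8-(4-methoxybenzyl)-2-(4-methoxyphenyl)-4H-chromen-4-one, via acid chloride 9 (not isolated), via ketene 10 (not isolated), via cyclobutenone 11 (not isolated), via dienylketene 12 (not isolated), via dienone tautomer 13 (not isolated)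
Conditions: Me2C=C(Cl)NMe2, CH2Cl2, 0 °C to rt; then 8 (3 equiv), Et3N (slow addition), 0 °C to rt; concentrate, PhMe, 100 °C
Reagents that add atoms: none
Why: Ketene–alkyne benzannulation of the Smith–Hoehn/Danheiser type, the closest known reaction being the annulation of aryl- and vinylketenes with ynol ethers to resorcinol monoethers. The chloroenamine converts 7 into acid chloride 9 without free HCl, Et3N removes the α-hydrogen (activated by the acyl chloride and by the pyranone as a vinylogous ketone) to give ketene 10, and [2+2] cycloaddition with 8, whose nucleophilic CH terminus bonds to the ketene sp carbon, gives 3-ethoxycyclobutenone 11. At 100 °C conrotatory 4π opening cleaves the former α-carbon-to-carbonyl bond of 11 to dienylketene 12, and disrotatory 6π electrocyclization of 12 onto pyranone C3 forms the C4a–C5 bond and gives dienone 13, whose C4a hydrogen lies between two carbonyl groups and enolizes at once to the aromatic, hydrogen-bonded 5-hydroxychromone 14. The four-membered ring is closed by the [2+2] step and opened again, and the six-membered ring A is closed by the 6π electrocyclization. No stereocenter is left in 14: the racemic centers of 7, 9, 11 and 13 are erased, and the geometry of 12 corrects itself because the ring opening is reversible and only the isomer with the pyranonyl group cis to the ketene is drained. The step needs ethoxy at C7 and benzyl at C8; the first is secured by the polarity of the ynol ether, the second by connectivity, since the benzyl-bearing carbon sits on the pyranone carbon attached to O1, whose only ring carbon neighbour is C3. The closure is polarity-matched, as C3 is the β-carbon of the enol ether O1–C2=C3 and the ketene carbon is electrophilic. Ketene dimerization is held back by excess 8 and slow addition of the base.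

Step 6
Reactants: 14 7-ethoxy-5-hydroxy-8-(4-methoxybenzyl)-2-(4-methoxyphenyl)-4H-chromen-4-one
Product: 15 5,7-dihydroxy-8-(4-hydroxybenzyl)-2-(4-hydroxyphenyl)-4H-chromen-4-one
Conditions: BBr3 (excess), CH2Cl2, −78 °C to rt; then MeOH, H2O, 0 °C
Reagents that add atoms: none
Why: Lewis acid-mediated cleavage of aryl alkyl ethers: bromide attacks the methyl and ethyl carbons of the boron-complexed ethers; the diarylmethane and the pyranone are expected to survive at or below room temperature, and hot aqueous acid, the condition for Wessely–Moser isomerization, is avoided.

## Compound list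

1 | pentane-2,4-dione | CC(=O)CC(C)=O | starting material
2 | methyl 4-methoxybenzoate | COC(=O)c1ccc(OC)cc1 | starting material
3 | 1-(4-methoxyphenyl)hexane-1,3,5-trione | CC(=O)CC(=O)CC(=O)c1ccc(OC)cc1 | intermediate
4 | 2-(4-methoxyphenyl)-6-methyl-4H-pyran-4-one | Cc1cc(=O)cc(-c2ccc(OC)cc2)o1 | intermediate
5 | 1-(chloromethyl)-4-methoxybenzene | COc1ccc(CCl)cc1 | starting material
6 | 2-(4-methoxyphenyl)-6-[2-(4-methoxyphenyl)ethyl]-4H-pyran-4-one | COc1ccc(CCc2cc(=O)cc(-c3ccc(OC)cc3)o2)cc1 | intermediate
7 | 3-(4-methoxyphenyl)-2-[6-(4-methoxyphenyl)-4-oxo-4H-pyran-2-yl]propanoic acid (racemic) | COc1ccc(CC(C(=O)O)c2cc(=O)cc(-c3ccc(OC)cc3)o2)cc1 | intermediate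
8 | ethoxyethyne | CCOC#C | starting material
9 | 3-(4-methoxyphenyl)-2-[6-(4-methoxyphenyl)-4-oxo-4H-pyran-2-yl]propanoyl chloride (racemic) | COc1ccc(CC(C(=O)Cl)c2cc(=O)cc(-c3ccc(OC)cc3)o2)cc1 | intermediate (not isolated)
10 | 3-(4-methoxyphenyl)-2-[6-(4-methoxyphenyl)-4-oxo-4H-pyran-2-yl]prop-1-en-1-one (ketene) | COc1ccc(CC(=C=O)c2cc(=O)cc(-c3ccc(OC)cc3)o2)cc1 | intermediate (not isolated)
11 | 3-ethoxy-4-(4-methoxybenzyl)-4-[6-(4-methoxyphenyl)-4-oxo-4H-pyran-2-yl]cyclobut-2-en-1-one (racemic) | CCOC1=CC(=O)C1(Cc1ccc(OC)cc1)c1cc(=O)cc(-c2ccc(OC)cc2)o1 | intermediate (not isolated)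
12 | (3E)-3-ethoxy-5-(4-methoxyphenyl)-4-[6-(4-methoxyphenyl)-4-oxo-4H-pyran-2-yl]penta-1,3-dien-1-one (dienylketene, pyranonyl cis to the ketene) | O=C=C/C(OCC)=C(/Cc1ccc(OC)cc1)c1cc(=O)cc(-c2ccc(OC)cc2)o1 | intermediate (not isolated)
13 | 7-ethoxy-8-(4-methoxybenzyl)-2-(4-methoxyphenyl)-4aH-chromene-4,5-dione (racemic at C4a) | O=C1C=C(OCC)C(Cc2ccc(OC)cc2)=C2OC(-c3ccc(OC)cc3)=CC(=O)C12 | intermediate (not isolated)
14 | 7-ethoxy-5-hydroxy-8-(4-methoxybenzyl)-2-(4-methoxyphenyl)-4H-chromen-4-one | CCOc1cc(O)c2c(=O)cc(-c3ccc(OC)cc3)oc2c1Cc1ccc(OC)cc1 | intermediate
15 | 5,7-dihydroxy-8-(4-hydroxybenzyl)-2-(4-hydroxyphenyl)-4H-chromen-4-one | O=c1cc(-c2ccc(O)cc2)oc2c(Cc3ccc(O)cc3)c(O)cc(O)c12 | target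

## Step count and least certain steps

Total step count: 6. Longest linear sequence: 6 steps (1 → 3 → 4 → 6 → 7 → 14 → 15).

**Step 5 (key step).**
- What may go wrong: the ketene may be consumed before the [2+2] step, by dimerization or by acylation of the nucleophilic pyranone carbonyl oxygen of a second molecule. The cyclobutenone may also open with the benzyl group turned inward and then undergo a 1,5-hydrogen shift from the benzylic CH2 to the ketene carbon, which does not return to the productive isomer. Both processes compete because the electrocyclization has to engage a pyranone C=C bond that is part of a cross-conjugated system.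
- Fallback (sets out from 5, returns at 15): ring A construction is given up for a cross-coupling at C8 of a finished flavone. Purchased 5,7-dimethoxy-2-(4-methoxyphenyl)-4H-chromen-4-one F1 would be iodinated with N-iodosuccinimide and CF3CO2H to 8-iodo-5,7-dimethoxy-2-(4-methoxyphenyl)-4H-chromen-4-one F2. With the 5-oxygen methylated, the electrophile should prefer C8, which is flanked by only one methoxy group. Compound 5 would be converted with zinc dust and LiCl in THF into (4-methoxybenzyl)zinc chloride F3. Negishi coupling of F2 with F3 (Pd(OAc)2, SPhos, THF) should give 5,7-dimethoxy-8-(4-methoxybenzyl)-2-(4-methoxyphenyl)-4H-chromen-4-one F4. Cleavage of its four methyl ethers with BBr3 as in step 6 would give 15.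

**Step 4.**
- What may go wrong: loss of carbon dioxide from the product during acidification or storage, since 7 is a vinylogous β-keto acid. Incomplete or unselective metalation of the secondary lateral position, and proton transfer from unreacted 6 to the carboxylated dianion, are further risks.
- Fallback (sets out from 4, returns at 7): the order of bond formation is reversed so that the carboxyl carbon enters at the more easily metalated methyl group and stays masked until it is needed. Compound 4 with LiN(SiMe3)2 (2 equiv) and di-tert-butyl dicarbonate would give tert-butyl 2-[6-(4-methoxyphenyl)-4-oxo-4H-pyran-2-yl]acetate F5. Its doubly activated CH2 would be alkylated with 5 (NaH, DMF, 0 °C) to tert-butyl 3-(4-methoxyphenyl)-2-[6-(4-methoxyphenyl)-4-oxo-4H-pyran-2-yl]propanoate F6. Anhydrous CF3CO2H in CH2Cl2 would release 7 just before step 5.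

**Step 3.**
- What may go wrong: over-alkylation through proton exchange between the product and the lateral carbanion, and slow reaction of the benzylic chloride at low temperature, which gives the carbanion time to add to a second pyranone.
- Fallback (sets out from 1, returns at 6): the benzyl unit is introduced at the open-chain stage, where terminal alkylation of a diketone dianion is reliable. The dianion of 1 (LiN(i-Pr)2, 2 equiv, THF) would be alkylated with 5 to 6-(4-methoxyphenyl)hexane-2,4-dione F7. Aroylation of F7 with 2 at its remaining methyl group (NaH, DME, reflux, as in step 1) would give 1,7-bis(4-methoxyphenyl)heptane-1,3,5-trione F8. Cyclodehydration as in step 2 would give 6.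

**Step 6.**
- What may go wrong: acid-mediated loss or migration of the C8 benzyl group by ipso-protonation of the electron-rich ring A (retro-Friedel–Crafts), and incomplete cleavage of the ethyl ether, which reacts more slowly than the methyl ethers.
- Fallback (sets out from 14, returns at 15): the mode of cleavage is changed from electrophilic activation of the ether oxygen to SN2 attack at the alkyl carbons in a basic medium. NaSEt (excess) in DMF at 130 °C, followed by acidic work-up, keeps ring A as a phenoxide throughout, so it cannot be protonated at C8. This fallback makes no new compound (F0).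

## Further compounds

F1 | step 5 | 5,7-dimethoxy-2-(4-methoxyphenyl)-4H-chromen-4-one (purchased) | COc1ccc(cc1)-c1cc(=O)c2c(OC)cc(OC)cc2o1
F2 | step 5 | 8-iodo-5,7-dimethoxy-2-(4-methoxyphenyl)-4H-chromen-4-one | COc1ccc(cc1)-c1cc(=O)c2c(OC)cc(OC)c(I)c2o1
F3 | step 5 | (4-methoxybenzyl)zinc chloride | COc1ccc(C[Zn]Cl)cc1
F4 | step 5 | 5,7-dimethoxy-8-(4-methoxybenzyl)-2-(4-methoxyphenyl)-4H-chromen-4-one | COc1ccc(Cc2c(OC)cc(OC)c3c(=O)cc(-c4ccc(OC)cc4)oc23)cc1
F5 | step 4 | tert-butyl 2-[6-(4-methoxyphenyl)-4-oxo-4H-pyran-2-yl]acetate | CC(C)(C)OC(=O)Cc1cc(=O)cc(-c2ccc(OC)cc2)o1
F6 | step 4 | tert-butyl 3-(4-methoxyphenyl)-2-[6-(4-methoxyphenyl)-4-oxo-4H-pyran-2-yl]propanoate (racemic) | CC(C)(C)OC(=O)C(Cc1ccc(OC)cc1)c1cc(=O)cc(-c2ccc(OC)cc2)o1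
F7 | step 3 | 6-(4-methoxyphenyl)hexane-2,4-dione | CC(=O)CC(=O)CCc1ccc(OC)cc1
F8 | step 3 | 1,7-bis(4-methoxyphenyl)heptane-1,3,5-trione | COc1ccc(CCC(=O)CC(=O)CC(=O)c2ccc(OC)cc2)cc1
F0 | step 6 | none | none
A1 | alternative 1 | 1-[2,4,6-trihydroxy-3-(4-methoxybenzyl)phenyl]ethan-1-one | CC(=O)c1c(O)cc(O)c(Cc2ccc(OC)cc2)c1O
A2 | alternative 1 | (E)-1-[2-hydroxy-4,6-dimethoxy-3-(4-methoxybenzyl)phenyl]-3-(4-methoxyphenyl)prop-2-en-1-one | COc1ccc(/C=C/C(=O)c2c(O)c(Cc3ccc(OC)cc3)c(OC)cc2OC)cc1
A3 | alternative 2 | 5,7-dihydroxy-2-(4-hydroxyphenyl)-4H-chromen-4-one | O=c1cc(-c2ccc(O)cc2)oc2cc(O)cc(O)c12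
A4 | alternative 2 | 4-methylidenecyclohexa-2,5-dien-1-one | C=C1C=CC(=O)C=C1
A5 | alternative 2 | 5,7-dihydroxy-6-(4-hydroxybenzyl)-2-(4-hydroxyphenyl)-4H-chromen-4-one | O=c1cc(-c2ccc(O)cc2)oc2cc(O)c(Cc3ccc(O)cc3)c(O)c12
A6 | alternative 3 | ethyl 5-(4-methoxyphenyl)-4-[6-(4-methoxyphenyl)-4-oxo-4H-pyran-2-yl]-3-oxopentanoate (racemic) | CCOC(=O)CC(=O)C(Cc1ccc(OC)cc1)c1cc(=O)cc(-c2ccc(OC)cc2)o1
A7 | alternative 3 | 5,7-dihydroxy-8-(4-methoxybenzyl)-2-(4-methoxyphenyl)-4H-chromen-4-one | O=c1cc(-c2ccc(OC)cc2)oc2c(Cc3ccc(OC)cc3)c(O)cc(O)c12
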